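(All runs were computed with constants of no real substance; noise was put on by code.)

In the west run a small charge of 10 mM solid electrophile against 19 mM nucleophile shows no solid at 50.0 min, with target at 52% of that charge; the east run, with 40 mM charged, still holds 20.0 mM of solid while [target] reads 5.20 mM. So I take the nucleophile as the limiting reagent.

| setting | west | east | north | flask |
|---|---|---|---|---|
| solid electrophile | 10 mM | 40 mM | 20 mM | 20 mM |
| nucleophile | 19 mM | 19 mM | 28 mM | 19.0 mM |
| remark | run made earlier | run made earlier | run made earlier |  |
| time |  |  |  | 80 min |

| run | time / min | solid electrophile / % | target / % |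
|---|---|---|---|
| west | 4.00 | 0 | 39 |
| west | 8.00 | 3 | 49 |
| west | 15.0 | 3 | 51 |
| west | 25.0 | 0 | 49 |
| west | 50.0 | 0 | 52 |
| east | 4.00 | 63 | 11 |
| east | 8.00 | 57 | 12 |
| east | 15.0 | 56 | 13 |
| east | 25.0 | 57 | 11 |
| east | 50.0 | 50 | 13 |
| north | 4.00 | 29 | 26 |
| north | 12.0 | 8 | 36 |
| north | 20.0 | 4 | 32 |
| north | 30.0 | 3 | 34 |
| north | 50.0 | 3 | 39 |

(standard deviation of a reading: 2 percentage points)

- the analysis behind the earlier runs scatters by 2 percentage points, standard deviation
- at the start none of the solid electrophile is in solution
- what has only dissolved of solid electrophile counts as not reacted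
- the earlier runs do not show how much of nucleophile is bound; that part of a forecast is a guess

- part of the solid electrophile that has reacted (what has only dissolved counts as not reacted) at 80 min
- share of the unused nucleophile that is free and not bound as protonated nucleophile, at 80 min

I replace each plateau by the mean of its last 4 readings; the west mean is 50.2%, and its last reading lies 1.8 percentage points from it, against a scatter of 2 points. The yield on nucleophile y, mean plateau [target] per nucleophile charged, is the mean of the 3 runs:

y = (0.264 + 0.258 + 0.252) / 3 = 0.258

I assume that each target also binds one nucleophile as protonated nucleophile, which gives this ledger for the 19.0 mM in the flask: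

into target: 4.90 mM
bound as protonated nucleophile: 4.90 mM
unread: 9.19 mM

If the unread part reacts with no electrophile, c is 24.5%; if the whole of it goes like the rest, two nucleophile for each electrophile reacted, c is 47.5%. I commit to the middle, 36.0%, and guess the free share near zero.

The forecast gives 83% and 5%, saying “Free nucleophile should be almost gone, though this is a guess”, and its c stands above my 47.5%.

The flask gives 34.0% and 0.200%.

    nucleophile + acid set free ⇌ protonated nucleophile, settled at all times (K = 4.30 × 10⁵ M⁻¹)
    nucleophile + target → over-reaction product (k = 0.170 M⁻¹ s⁻¹)
    solid electrophile ⇌ electrophile, rate k3*(cs3 - [electrophile]) while solid is left; crystals form when [electrophile] > cs3 (solubility = 11.0 mM, k = 0.00930 s⁻¹)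
    electrophile + nucleophile → acid set free + target (k = 0.510 M⁻¹ s⁻¹)
    2 nucleophile → self-condensation product (k = 0.100 M⁻¹ s⁻¹)

In the flask 6.80 mM has reacted, which lies between my two cases, and target at 29.2% makes the yield on nucleophile 0.308 at 80.0 min, against the 0.258 I read from the earlier runs. The neighbouring flask with 34 mM solid electrophile keeps 0.060% of its nucleophile unbound, and the same ledger over its larger charge gives 21.2%. Its target stands at 17.2%, a yield on nucleophile of 0.308, and its c is 20.0%, which is 6.80 mM reacted.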